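**Retrosynthetic overview**
1. Numbering (atisane type): ring B = C5–C6–C7–C8–C9–C10, with isopropenyl (C4) on C5 and methyl (C20) plus the chain C1–C2–C3 on C10; δ-lactone C3(=O)–O–C9; bicyclo[2.2.2]octane with bridgeheads C8 and C12 and bridges C9–C11, C14–C13 (OAc on C14) and C15(=O)–C16(=C17H2).
2. Enabling feature: ketone C15 sits on quaternary C8, whose neighbour C9 carries the lactone oxygen and which also holds C14 (O–C9–C8(C14)–C15=O). This α-quaternary β-oxy ketone is the retron of an epoxy-alcohol semipinacol shift. The ring C8–C14–C13–C12–C16–C15 is therefore traced back to the cyclopentanol ring C15–C16–C12–C13–C14 of a bicyclo[3.2.1]oct-2-en-1-ol whose C8=C9 bond is the tetrasubstituted alkene of ring B.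
3. Key disconnection: epoxidation of C8=C9, shift of C14 from C15 to C8 (cyclopentane → cyclohexanone, bicyclo[3.2.1]octene → bicyclo[2.2.2]octanone) and lactonisation of the new C9–O with the C3 acid, in one flask. What remains is OTBS → OAc at C14 and methylenation at C16.
4. The bridged allylic alcohol is cut at C8–C15 (Nozaki–Hiyama–Kishi closure) and C9–C11 (Negishi coupling) into a ring B bromo enol triflate and an enantiopure 2-silyloxy-4-(iodomethyl)cyclopentanone.
5. Ring order: ring B (asymmetric conjugate addition/Michael on 2-methylcyclohex-2-enone); cyclopentane (from cyclopent-3-enylmethanol, desymmetrised); carbocycle C15–C8=C9–C11–C12–C16 (step 9); ring expansion to the bicyclo[2.2.2]octane together with the δ-lactone (step 11).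

Key step: step 11

Remark: the catalyst antipodes in steps 1 and 6 are taken to be those that deliver the configurations drawn, and cyclopent-3-en-1-ylmethanol is taken as commercial (otherwise one reduction from cyclopent-3-ene-1-carboxylic acid).

**Route**

Step 1
Reactants: 1 2-methylcyclohex-2-en-1-one; 2 isopropenylmagnesium bromide; 3 methyl acrylate
Product: 5 methyl 3-[(1S,6S)-1-methyl-2-oxo-6-(prop-1-en-2-yl)cyclohexyl]propanoate, via magnesium enolate 4 (not isolated)
Conditions: 2, Cu(OTf)2 (3 mol%), chiral imidazolinium salt (carbene ligand precursor, 4 mol%), Et2O, 0 °C; then 3, THF, −78 → −20 °C; aq. NH4Cl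
Reagents that add atoms: none
Why: Copper-catalysed asymmetric conjugate addition of the Grignard reagent to the α-methyl enone sets C5 under ligand control, and the regiodefined magnesium enolate 4 then undergoes Michael addition to 3 on the face anti to the adjacent isopropenyl group, which sets the quaternary C10 with the chain trans to isopropenyl.

Step 2
Reactants: 5 methyl 3-[(1S,6S)-1-methyl-2-oxo-6-(prop-1-en-2-yl)cyclohexyl]propanoate
Product: 7 methyl 3-[(1S,6S)-3-bromo-1-methyl-2-oxo-6-(prop-1-en-2-yl)cyclohexyl]propanoate, via lithium enolate 6 (not isolated)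
Conditions: LiN(SiMe3)2, THF, −78 °C; then NBS, −78 °C; aq. NH4Cl
Reagents that add atoms: N-bromosuccinimide, O=C1CCC(=O)N1Br
Why: Enolisation can only occur toward C8 because C10 is quaternary and the ketone is more acidic than the ester, and the lithium enolate is brominated by NBS (electrophilic α-bromination of an enolate); the new C8 centre is a mixture that is erased in step 3.

Step 3
Reactants: 7 methyl 3-[(1S,6S)-3-bromo-1-methyl-2-oxo-6-(prop-1-en-2-yl)cyclohexyl]propanoate
Product: 9 methyl 3-[(1S,6S)-3-bromo-1-methyl-6-(prop-1-en-2-yl)-2-(trifluoromethanesulfonyloxy)cyclohex-2-en-1-yl]propanoate, via potassium enolate 8 (not isolated)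
Conditions: KN(SiMe3)2, THF, −78 °C; then PhNTf2, −78 → 0 °C; aq. NH4Cl
Reagents that add atoms: N-phenylbis(trifluoromethanesulfonimide), O=S(=O)(N(c1ccccc1)S(=O)(=O)C(F)(F)F)C(F)(F)F
Why: The remaining acidic C8–H is removed and the enolate oxygen is trapped with PhNTf2 (enol triflate formation), giving the C8(Br)=C9(OTf) alkene with two differentiated coupling handles; a Favorskii pathway is excluded because C10 carries no hydrogen.

Step 4
Reactants: 10 cyclopent-3-en-1-ylmethanol
Product: 11 4-(iodomethyl)cyclopent-1-ene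
Conditions: I2, PPh3, imidazole, CH2Cl2, 0 → 23 °C
Reagents that add atoms: iodine, II
Why: Appel-type iodination of the primary alcohol by SN2 displacement of the alkoxyphosphonium ion; no stereocentre is involved.

Step 5
Reactants: 11 4-(iodomethyl)cyclopent-1-ene
Product: 12 (1R,2S,4s)-4-(iodomethyl)cyclopentane-1,2-diol (meso, both hydroxyls trans to the iodomethyl group)
Conditions: OsO4 (2 mol%), NMO, acetone/H2O, 0 → 23 °C
Reagents that add atoms: N-methylmorpholine N-oxide, C[N+]1([O-])CCOCC1; water, O
Why: Osmium-catalysed syn-dihydroxylation with NMO as co-oxidant, in which OsO4 should add to the cyclopentene face anti to the iodomethyl group, so that the meso cis-diol trans to C11 is the main product.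

Step 6
Reactants: 12 (1R,2S,4s)-4-(iodomethyl)cyclopentane-1,2-diol
Product: 13 (1R,2S,4R)-2-[(tert-butyldimethylsilyl)oxy]-4-(iodomethyl)cyclopentan-1-ol
Conditions: TBSCl, chiral amino-acid-derived N-methylimidazole catalyst (20 mol%), i-Pr2NEt, THF, −40 °C
Reagents that add atoms: tert-butyldimethylsilyl chloride, CC(C)(C)[Si](C)(C)Cl
Why: Catalytic enantioselective monosilylation of a meso cis-1,2-diol (desymmetrisation by a chiral Lewis-base catalyst), the catalyst antipode being chosen to silylate the hydroxyl at the S-configured carbinol carbon, which fixes the absolute configuration of C12 and C14.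

Step 7
Reactants: 13 (1R,2S,4R)-2-[(tert-butyldimethylsilyl)oxy]-4-(iodomethyl)cyclopentan-1-ol
Product: 14 (2S,4S)-2-[(tert-butyldimethylsilyl)oxy]-4-(iodomethyl)cyclopentan-1-one
Conditions: DMP, CH2Cl2, 0 → 23 °C
Reagents that add atoms: none
Why: Dess–Martin oxidation of the secondary alcohol under nearly neutral conditions, which should leave the α-silyloxy stereocentre (C14) and the primary iodide untouched.

Step 8
Reactants: 14 (2S,4S)-2-[(tert-butyldimethylsilyl)oxy]-4-(iodomethyl)cyclopentan-1-one; 9 methyl 3-[(1S,6S)-3-bromo-1-methyl-6-(prop-1-en-2-yl)-2-(trifluoromethanesulfonyloxy)cyclohex-2-en-1-yl]propanoate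
Product: 16 methyl 3-[(1S,6S)-3-bromo-2-{[(1S,3S)-3-[(tert-butyldimethylsilyl)oxy]-4-oxocyclopentyl]methyl}-1-methyl-6-(prop-1-en-2-yl)cyclohex-2-en-1-yl]propanoate, via alkylzinc iodide 15 (not isolated)
Conditions: 14, Zn dust, LiCl, THF, 25 °C; then 9, PdCl2(dppf) (5 mol%), THF, 45 °C
Reagents that add atoms: none
Why: Negishi sp3–sp2 cross-coupling: zinc inserts into the primary C–I bond (ketone and silyl ether are tolerated) and zerovalent palladium should add oxidatively to the enol triflate in preference to the hindered tetrasubstituted C–Br bond, which forms C9–C11 without touching a stereocentre.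

Step 9
Reactants: 16 vinyl bromide ketone
Product: 17 bridged allylic alcohol methyl ester (bicyclo[3.2.1]oct-2-en-1-ol fused to ring B at C8=C9)
Conditions: CrCl2 (6 equiv), NiCl2 (5 mol%), DMF, 23 → 50 °C
Reagents that add atoms: none
Why: Intramolecular Nozaki–Hiyama–Kishi addition of the vinyl bromide to the cyclopentanone closes the ring C15–C8=C9–C11–C12–C16 by 6-exo-trig attack on the carbonyl; the one-carbon tether from C12 allows attack only on the carbonyl face cis to C11, so the C15 hydroxyl ends cis to the C14 silyloxy group and the C13–C14 bridge lies on the ring B face that carries the C10 methyl.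

Step 10
Reactants: 17 bridged allylic alcohol methyl ester
Product: 18 bridged allylic alcohol carboxylic acid
Conditions: LiOH·H2O, THF/MeOH/H2O, 23 °C; then 1 M HCl, 0 °C, to pH 3
Reagents that add atoms: lithium hydroxide, [Li+].[OH-]
Why: Saponification of the methyl ester (acyl–oxygen cleavage by hydroxide) frees the C3 acid needed for the lactone; the bridgehead alcohol can neither ionise nor undergo retro-aldol cleavage and no stereocentre is affected.

Step 11
Reactants: 18 bridged allylic alcohol carboxylic acid
Product: 21 14-O-(tert-butyldimethylsilyl)-14-O-deacetyl-17-norcrotobarin, via epoxy acid 19 (not isolated), via hydroxy keto acid 20 (not isolated)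
Conditions: mCPBA, CH2Cl2, 0 °C; then BF3·OEt2 (20 mol%), 4 Å MS, −78 → 23 °C
Reagents that add atoms: 3-chloroperbenzoic acid, O=C(OO)c1cccc(Cl)c1
Why: The peracid should epoxidise the electron-rich tetrasubstituted C8=C9 bond on its exo face (syn to the C16 bridge, anti to the C13–C14 bridge and to the axial C10 methyl), and Lewis-acid activation of the resulting 2,3-epoxy alcohol breaks the C8–O bond while C14 shifts from C15 to C8 antiperiplanar to it and C15 becomes the ketone. The closest known reaction is the Lewis-acid-promoted semipinacol rearrangement of 2,3-epoxy tertiary alcohols to β-hydroxy ketones with an α-quaternary centre, here in its ring-expanding form, which is at the same time the bicyclo[3.2.1]oct-2-yl to bicyclo[2.2.2]oct-2-yl Wagner–Meerwein shift driven by the carbinol oxygen. The cyclopentane C15–C16–C12–C13–C14 grows by one atom (C8) to the ring C8–C14–C13–C12–C16–C15 through a suprafacial 1,2-alkyl shift, and the δ-lactone then closes by 6-exo-trig acyl substitution of the C3 acid by the tertiary C9 hydroxyl under the same acid. C9 is set by the face of epoxidation, C8 by inversion (C14 enters anti to the epoxide oxygen) and C14 migrates with retention, so that O–C9 and C15 end cis, C14 trans to them, and the lactone is cis-fused to the C1 chain. The step needs attack on the tetrasubstituted alkene rather than on isopropenyl (electron richness), exo rather than endo attack (shape of the bicycle plus the axial methyl), and C8–O rather than C9–O cleavage with C14 rather than C16 migrating, which is secured because only the C15–C14 bond is antiperiplanar to the exo C8–O bond, the carbinol oxygen assists, and the α-silyloxy group raises the migratory aptitude of C14.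

Step 12
Reactants: 21 14-O-(tert-butyldimethylsilyl)-14-O-deacetyl-17-norcrotobarin
Product: 22 14-O-deacetyl-17-norcrotobarin
Conditions: HF·pyridine, THF, 0 → 23 °C
Reagents that add atoms: none
Why: Fluoride-induced desilylation (formation of the strong Si–F bond) under mildly acidic conditions, chosen to avoid an alkoxide that could open the C14 β-hydroxy ketone by retro-aldol cleavage; the configuration at C14 is retained.

Step 13
Reactants: 22 14-O-deacetyl-17-norcrotobarin
Product: 23 17-norcrotobarin
Conditions: Ac2O, pyridine, DMAP (cat.), CH2Cl2, 23 °C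
Reagents that add atoms: acetic anhydride, CC(=O)OC(C)=O
Why: DMAP-catalysed acylation of the secondary C14 alcohol with retention of configuration, the amine bases being too weak to cause retro-aldol cleavage or lactone opening.

Step 14
Reactants: 23 17-norcrotobarin
Product: 24 crotobarin
Conditions: (CH2O)n, N-methylanilinium trifluoroacetate, THF, 65 °C
Reagents that add atoms: formaldehyde (as paraformaldehyde), C=O
Why: Mannich-type α-methylenation (aminomethylation by the iminium ion of formaldehyde and N-methylaniline, then β-elimination of the amine) at C16, the only enolisable position of the C15 ketone since C8 is quaternary; no stereocentre is formed.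

**Compound list**
1 | 2-methylcyclohex-2-en-1-one | CC1=CCCCC1=O | starting material
2 | isopropenylmagnesium bromide (prop-1-en-2-ylmagnesium bromide) | CC(=C)[Mg]Br | starting material
3 | methyl acrylate | C=CC(=O)OC | starting material
4 | bromomagnesium (S)-2-methyl-3-(prop-1-en-2-yl)cyclohex-1-en-1-olate | CC1=C(O[Mg]Br)CCC[C@H]1C(C)=C | intermediate
5 | methyl 3-[(1S,6S)-1-methyl-2-oxo-6-(prop-1-en-2-yl)cyclohexyl]propanoate (chain trans to isopropenyl) | O=C1CCC[C@@H](C(=C)C)[C@]1(C)CCC(=O)OC | intermediate
6 | lithium enolate of 5 (C8=C9 enolate) | [Li]OC1=CCC[C@@H](C(=C)C)[C@]1(C)CCC(=O)OC | intermediate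
7 | methyl 3-[(1S,6S)-3-bromo-1-methyl-2-oxo-6-(prop-1-en-2-yl)cyclohexyl]propanoate (epimers at the C–Br carbon) | O=C1C(Br)CC[C@@H](C(=C)C)[C@]1(C)CCC(=O)OC | intermediate
8 | potassium enolate of 7 | [K]OC1=C(Br)CC[C@@H](C(=C)C)[C@]1(C)CCC(=O)OC | intermediate
9 | methyl 3-[(1S,6S)-3-bromo-1-methyl-6-(prop-1-en-2-yl)-2-(trifluoromethanesulfonyloxy)cyclohex-2-en-1-yl]propanoate | O=S(=O)(OC1=C(Br)CC[C@@H](C(=C)C)[C@]1(C)CCC(=O)OC)C(F)(F)F | intermediate
10 | cyclopent-3-en-1-ylmethanol | OCC1CC=CC1 | starting material
11 | 4-(iodomethyl)cyclopent-1-ene | ICC1CC=CC1 | intermediate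
12 | (1R,2S,4s)-4-(iodomethyl)cyclopentane-1,2-diol (meso; cis-diol trans to CH2I) | O[C@@H]1C[C@@H](CI)C[C@@H]1O | intermediate
13 | (1R,2S,4R)-2-[(tert-butyldimethylsilyl)oxy]-4-(iodomethyl)cyclopentan-1-ol | O[C@@H]1C[C@@H](CI)C[C@@H]1O[Si](C)(C)C(C)(C)C | intermediate
14 | (2S,4S)-2-[(tert-butyldimethylsilyl)oxy]-4-(iodomethyl)cyclopentan-1-one (OTBS trans to CH2I) | O=C1C[C@@H](CI)C[C@@H]1O[Si](C)(C)C(C)(C)C | intermediate
15 | {[(1S,3S)-3-[(tert-butyldimethylsilyl)oxy]-4-oxocyclopentyl]methyl}zinc iodide | O=C1C[C@@H](C[Zn]I)C[C@@H]1O[Si](C)(C)C(C)(C)C | intermediate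
16 | methyl 3-[(1S,6S)-3-bromo-2-{[(1S,3S)-3-[(tert-butyldimethylsilyl)oxy]-4-oxocyclopentyl]methyl}-1-methyl-6-(prop-1-en-2-yl)cyclohex-2-en-1-yl]propanoate | O=C1C[C@@H](CC2=C(Br)CC[C@@H](C(=C)C)[C@]2(C)CCC(=O)OC)C[C@@H]1O[Si](C)(C)C(C)(C)C | intermediate
17 | bridged allylic alcohol methyl ester: ring B alkene C8=C9 inside a bicyclo[3.2.1]oct-2-ene (C15 bridgehead carbinol on C8, C11 on C9, C16 one-carbon bridge, C13–C14 bridge on the face of the C10 methyl, 14-OTBS exo and cis to 15-OH), C10 chain CH2CH2CO2Me | O[C@@]12C[C@@H](CC3=C1CC[C@@H](C(=C)C)[C@]3(C)CCC(=O)OC)C[C@@H]2O[Si](C)(C)C(C)(C)C | intermediate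
18 | carboxylic acid of 17 | O[C@@]12C[C@@H](CC3=C1CC[C@@H](C(=C)C)[C@]3(C)CCC(=O)O)C[C@@H]2O[Si](C)(C)C(C)(C)C | intermediate
19 | 8,9-epoxide of 18 (oxygen on the face of the C1 chain, exo) | O[C@@]12C[C@@H](C[C@@]34O[C@]31CC[C@@H](C(=C)C)[C@]4(C)CCC(=O)O)C[C@@H]2O[Si](C)(C)C(C)(C)C | intermediate
20 | 9-hydroxy-15-oxo acid with the bicyclo[2.2.2]octane in place (seco acid of 21) | C1C(=O)[C@]23CC[C@@H](C(=C)C)[C@](C)(CCC(=O)O)[C@@]2(O)C[C@H]1C[C@@H]3O[Si](C)(C)C(C)(C)C | intermediate
21 | 14-O-(tert-butyldimethylsilyl)-14-O-deacetyl-17-norcrotobarin (C16 is CH2) | C1C(=O)[C@]23CC[C@@H](C(=C)C)[C@]4(C)CCC(=O)O[C@@]42C[C@H]1C[C@@H]3O[Si](C)(C)C(C)(C)C | intermediate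
22 | 14-O-deacetyl-17-norcrotobarin | C1C(=O)[C@]23CC[C@@H](C(=C)C)[C@]4(C)CCC(=O)O[C@@]42C[C@H]1C[C@@H]3O | intermediate
23 | 17-norcrotobarin | C1C(=O)[C@]23CC[C@@H](C(=C)C)[C@]4(C)CCC(=O)O[C@@]42C[C@H]1C[C@@H]3OC(C)=O | intermediate
24 | crotobarin | C=C1C(=O)[C@]23CC[C@@H](C(=C)C)[C@]4(C)CCC(=O)O[C@@]42C[C@H]1C[C@@H]3OC(C)=O | target

**Step count:** 14 steps in total. Longest linear sequence: 11 steps (steps 4–14).

**Steps most likely to fail**

Step 11. The epoxide may ionise at C9 instead of C8 (followed by unwanted shifts), or the peracid may attack the isopropenyl group, so that the C14 shift is not the main pathway. The fallback sets out from ester 17 (step 10 is then skipped) and comes back at 21. N-Bromosuccinimide in CH2Cl2/i-PrOH at −20 °C should form a bromonium ion on the same exo face and trigger the same C14 shift (halonium-induced semipinacol rearrangement), leaving bromine at C9 in the 9-bromo-15-keto methyl ester F1. AgOTf in CH2Cl2 then ionises the tertiary C9–Br bond, and the ester carbonyl of the cis-disposed C1–C3 chain captures the cation with loss of its methyl group, closing the δ-lactone to give 21.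

Step 9. Insertion of nickel into the tetrasubstituted C8–Br bond may be slow, and protodebromination may outrun addition to the hindered ketone. The fallback reverses the order of bond formation; it sets out from 5 and 14 and comes back at 17. Lithium enolate 6 adds to ketone 14 anti to the silyloxy group (aldol addition, C8–C15), and trapping with Me3SiCl gives the silyl-protected aldol F2. KN(SiMe3)2 and PhNTf2 give the tetrasubstituted enol triflate F3. An intramolecular nickel-catalysed reductive coupling of the enol triflate with the primary iodide (NiBr2·glyme, 4,4′-di-tert-butyl-2,2′-bipyridine, Mn, DMA) forms C9–C11 and gives the trimethylsilyl ether F4. K2CO3 in MeOH removes the silyl group to give 17.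

Step 1. Enantioselectivity may erode with an alkenyl Grignard reagent, and the magnesium enolate may oligomerise the acrylate. The fallback sets out from cyclohex-2-en-1-one and comes back at 5. Potassium isopropenyltrifluoroborate with [RhCl(cod)]2 and (R)-BINAP (asymmetric conjugate addition of an alkenylboron reagent) should give (R)-3-(prop-1-en-2-yl)cyclohexan-1-one F5. Kinetic enolisation away from the substituent (LiN(i-Pr)2, Me3SiCl) gives the silyl enol ether F6, and Pd(OAc)2 (Saegusa–Ito oxidation) gives (R)-5-(prop-1-en-2-yl)cyclohex-2-en-1-one F7. α′-Methylation (LiN(i-Pr)2, MeI) gives the 6-methyl enone F8. A second α′-deprotonation and Michael addition to methyl acrylate, anti to the isopropenyl group, gives the enone ester F9. Conjugate reduction with LiBH(s-Bu)3 at −78 °C gives 5.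

Further compounds
F1 | step 11 | 9-bromo-15-keto methyl ester with the bicyclo[2.2.2]octane in place (bromine at C9 on the face of the C1 chain) | C1C(=O)[C@]23CC[C@@H](C(=C)C)[C@](C)(CCC(=O)OC)[C@@]2(Br)C[C@H]1C[C@@H]3O[Si](C)(C)C(C)(C)C
F2 | step 9 | silyl-protected aldol of 5 and 14 (C8–C15 bond, 15-OSiMe3 cis to 14-OTBS, epimers at C8) | O=C1C(CC[C@@H](C(=C)C)[C@]1(C)CCC(=O)OC)[C@@]2(O[Si](C)(C)C)C[C@@H](CI)C[C@@H]2O[Si](C)(C)C(C)(C)C
F3 | step 9 | enol triflate of F2 (C8=C9, triflate on C9) | O=S(=O)(OC1=C(CC[C@@H](C(=C)C)[C@]1(C)CCC(=O)OC)[C@@]2(O[Si](C)(C)C)C[C@@H](CI)C[C@@H]2O[Si](C)(C)C(C)(C)C)C(F)(F)F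
F4 | step 9 | 15-O-trimethylsilyl ether of 17 | C[Si](C)(C)O[C@@]12C[C@@H](CC3=C1CC[C@@H](C(=C)C)[C@]3(C)CCC(=O)OC)C[C@@H]2O[Si](C)(C)C(C)(C)C
F5 | step 1 | (R)-3-(prop-1-en-2-yl)cyclohexan-1-one | O=C1CCC[C@@H](C(=C)C)C1
F6 | step 1 | (R)-trimethyl{[5-(prop-1-en-2-yl)cyclohex-1-en-1-yl]oxy}silane | C[Si](C)(C)OC1=CCC[C@@H](C(=C)C)C1
F7 | step 1 | (R)-5-(prop-1-en-2-yl)cyclohex-2-en-1-one | O=C1C=CC[C@@H](C(=C)C)C1
F8 | step 1 | (5R)-6-methyl-5-(prop-1-en-2-yl)cyclohex-2-en-1-one (epimers at C6) | O=C1C=CC[C@@H](C(=C)C)C1C
F9 | step 1 | methyl 3-[(1S,6S)-1-methyl-2-oxo-6-(prop-1-en-2-yl)cyclohex-3-en-1-yl]propanoate | O=C1C=CC[C@@H](C(=C)C)[C@]1(C)CCC(=O)OC
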